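At early times E falls in both runs, and two chemists read those falls differently.

the same everywhere: E 0.15 M
- Thursday's: Q 0.34 M; run made earlier
- Monday's: Q 0.58 M; run made earlier
- teal: Q 0.230 M; time 1.0 h
- red: Q 0.450 M; time 1.0 h

| run | time / min | E / % | X / % |
|---|---|---|---|
| Thursday's | 2.50 | 92.7 | 3.7 |
| Thursday's | 4.00 | 92.5 | 3.8 |
| Thursday's | 6.00 | 88.8 | 6.5 |
| Thursday's | 8.00 | 84.4 | 8.0 |
| Thursday's | 12.0 | 77.9 | 10.4 |
| Thursday's | 20.0 | 71.7 | 15.1 |
| Thursday's | 30.0 | 62.5 | 14.8 |
| Monday's | 1.50 | 92.9 | 3.7 |
| Monday's | 5.00 | 81.6 | 8.1 |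
| Monday's | 8.00 | 75.7 | 13.7 |
| Monday's | 12.0 | 66.3 | 14.9 |
| Monday's | 20.0 | 54.9 | 19.6 |
| Monday's | 25.0 | 50.3 | 20.8 |
| Monday's | 30.0 | 46.4 | 21.2 |

(standard deviation of a reading: 1 percentage point)

- what has gone from E into another species counts as reacted, even if it can come back

- part of the E that has reacted at the end, teal
- part of the E that has reacted at the end, red
- what raising the concentration of Q from its lowest to its highest value here does to the part of the E that has reacted (changes below 5 percentage points count as none) (no change / it falls / it rises)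

The one who made the forecast holds that “At early times the loss scales roughly with Q·t”, with t the time, and gives 42% reacted for teal and 60% for red; the trend: it rises.

The other chemist sets Thursday's reading at 20.0 min beside Monday's at 12.0 min. Their products of charged Q and t stand in the ratio 1.02, yet E reads 66.3% on Monday, lower than Thursday's 71.7%, a gap of 5.4 percentage points against a scatter of 1 point. She reads this as Q wearing away on a clock of its own, so she compares runs at equal times, with E charged at 0.15 M.

Her frozen quantity is a, the natural logarithm of the factor by which E has fallen, divided by the Q charged. This is a pseudo-first-order reckoning. At 30.0 min, a reads 1.38 M⁻¹ on Thursday and 1.32 M⁻¹ on Monday, nearly equal, with mean 1.35 M⁻¹. At 12.0 min the mean is 0.722 M⁻¹. So a grows as t to the power 0.686, and carried to 1.0 h, the loss per molar of charge is 2.18 M⁻¹. Her own numbers, not the forecast's, are 39.4% for teal and 62.5% for red.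

The flask gives 35.3% for teal and 59.0% for red: it rises, by 24 points.

    E + Q → G + X (k = 6.50 × 10⁻⁴ M⁻¹ s⁻¹)
    X + Q → G + D (k = 4.50 × 10⁻⁴ M⁻¹ s⁻¹)
    D + Q → G + J (k = 0.00110 M⁻¹ s⁻¹)
    G + E ⇌ L, settled at all times (K = 180 M⁻¹)
    Q ⇌ Z (K = 3.10, k = 8.00 × 10⁻⁴ s⁻¹)

The forecast stands 6.7 points high on teal and close on red. The gap between red and teal comes from their difference in charged Q. Part of the reason teal stays low is the wearing away of Q: with Q held, teal reaches 68.6%, not 35.3%. Teal and red each keep 21.6% of their Q free at the end, and a reads 1.89 M⁻¹ in teal and 1.98 M⁻¹ in red, both below the carried 2.18 M⁻¹. Red's 1.0 h is 5.50 times 10.9 min, the relaxation half-life of Q and Z by that step alone, so the Q·t view has its region at times well under that half-life.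

For the neighbour, red with 1.8 M of Q, the carried a gives 98.0% reacted; the computed flask gives 95.6%.

The readings are calculated for substances that don't exist; noise was put on by code.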